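The cyclohexane ring is closed at C2–C3 (C1 = ring CMe2, C2 = the CH2 beside it, C3 = carbinol carbon): iodine–lithium exchange at a neopentyl C2 iodide and 6-exo attack of the alkyllithium on the C3 ester carbonyl give the ring ketone in one operation. The step exploits the quaternary C1 (no β-hydrogen, gem-dimethyl acceleration) and keeps C6 as an exocyclic methylene, so the acyclic precursor needs no tetrasubstituted alkene geometry. A C5 methyl stereocentre from (S)-methylsuccinate then fixes C3 and is erased by a carbonyl-ene reaction that builds C7–C8 and the C5=C6 alkene; directed epoxidation, C3 inversion, Wittig extension and late C8 oxidation complete the target.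

Key step: step 6

Remark on numbering: C4 = ring CH2 between C3 and C5, C5 = epoxide carbon bearing CH3, C6 = epoxide carbon bearing the side chain, C7 = side-chain CH2, C8 = ketone carbon, C9–C11 = the next three chain carbons.
Assumption: compounds 1, 3, 13 and 20 are taken as purchasable building blocks.
Remark on C8: compounds 14–17 are carried as mixtures of both C8 epimers (C8 left undefined in the SMILES), and the same holds for 18, 19 and 21–24, because C8 becomes the ketone carbon in the last step.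

Step 1
Reactants: 1 (2S)-4-methoxy-2-methyl-4-oxobutanoic acid
Product: 2 methyl (3S)-4-chloro-3-methyl-4-oxobutanoate
Conditions: (COCl)2, DMF (cat.), CH2Cl2, 0 °C to rt
Reagents that add atoms: oxalyl chloride, ClC(=O)C(Cl)=O
Why: Acyl chloride formation under Vilsmeier catalysis; the conditions are free of base, so the α-stereocentre (future C5) is not epimerised and the methyl ester stays intact.

Step 2
Reactants: 2 methyl (3S)-4-chloro-3-methyl-4-oxobutanoate; 3 trimethyl[(2-methylprop-1-en-1-yl)oxy]silane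
Product: 4 methyl (3S)-3,5,5-trimethyl-4,6-dioxohexanoate
Conditions: TiCl4, CH2Cl2, −78 °C; aqueous NaHCO3
Reagents that add atoms: none
Why: Mukaiyama-type C-acylation of the isobutyraldehyde silyl enol ether forms the C1–C6 bond and the quaternary C1 in one step, and the base-free low-temperature conditions should avoid ketene formation and hence loss of the C5 configuration.

Step 3
Reactants: 4 methyl (3S)-3,5,5-trimethyl-4,6-dioxohexanoate
Product: 5 methyl (3S)-6-hydroxy-3,5,5-trimethyl-4-oxohexanoate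
Conditions: NaBH4 (0.3 equiv), MeOH, −40 °C
Reagents that add atoms: none
Why: Chemoselective borohydride reduction, in which the unhindered aldehyde should react far faster than the doubly α-branched ketone or the ester, the low temperature suppressing retro-Claisen cleavage of the β-keto aldehyde.

Step 4
Reactants: 5 methyl (3S)-6-hydroxy-3,5,5-trimethyl-4-oxohexanoate
Product: 6 methyl (3S)-6-hydroxy-3,5,5-trimethyl-4-methylidenehexanoate
Conditions: Zn, CH2Br2, TiCl4, THF/CH2Cl2, 0 °C to rt
Reagents that add atoms: dibromomethane, BrCBr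
Why: Takai–Lombardo methylenation; the non-basic gem-dimetallic reagent converts hindered, enolisable ketones into 1,1-disubstituted alkenes without epimerising the adjacent C5 centre and does not attack esters.

Step 5
Reactants: 6 methyl (3S)-6-hydroxy-3,5,5-trimethyl-4-methylidenehexanoate
Product: 7 methyl (3S)-6-iodo-3,5,5-trimethyl-4-methylidenehexanoate
Conditions: PPh3, I2, imidazole, toluene, 80 °C
Reagents that add atoms: iodine, II
Why: Appel-type iodination, in which iodide displaces the oxyphosphonium group at the neopentyl-type C2 by SN2, heat compensating for the hindrance while the non-ionising medium should prevent homoallyl rearrangement.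

Step 6
Reactants: 7 methyl (3S)-6-iodo-3,5,5-trimethyl-4-methylidenehexanoate
Product: 10 (5S)-3,3,5-trimethyl-4-methylidenecyclohexan-1-one, via alkyllithium 8 (not isolated), via lithium hemiketal alkoxide 9 (not isolated)
Conditions: t-BuLi (2.1 equiv), Et2O/n-pentane, −100 to −78 °C, then warm to −20 °C; aqueous NH4Cl
Reagents that add atoms: none
Why: Two equivalents of t-BuLi effect iodine–lithium exchange at the neopentyl C2–I bond (the second equivalent destroys t-BuI), and the primary alkyllithium adds intramolecularly to the C3 ester carbonyl; loss of methoxide from the tetrahedral adduct gives the cyclohexanone. The closest known reaction type is the halogen–lithium exchange-initiated intramolecular acylation of organolithiums by esters and amides (Parham-type cyclisation, here in its alkyl iodide version). The carbocycle is closed in the 6-exo-trig mode by formation of the C2–C3 bond. No new stereocentre arises (C3 becomes the carbonyl carbon and is set in step 7), and the C5 centre, β to the new ketone, cannot epimerise. The step needs the exchange to outrun direct attack of t-BuLi on the ester, deprotonation α to the ester and the anionic 1,2-vinyl shift of the homoallylic lithium species; the iodide (exchange is essentially instantaneous at −100 °C), the quaternary C1 (no β-hydrogen, gem-dimethyl acceleration of ring closure) and the low temperature should secure this.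

Step 7
Reactants: 10 (5S)-3,3,5-trimethyl-4-methylidenecyclohexan-1-one
Product: 12 triethyl{[(1S,5S)-3,3,5-trimethyl-4-methylidenecyclohexyl]oxy}silane, via lithium alkoxide 11 (not isolated)
Conditions: LiBH(s-Bu)3, THF, −78 °C; then Et3SiOTf, 2,6-lutidine, −78 to 0 °C
Reagents that add atoms: triethylsilyl trifluoromethanesulfonate, CC[Si](CC)(CC)OS(=O)(=O)C(F)(F)F
Why: Diastereoselective ketone reduction with a bulky trialkylborohydride; in the chair with the C5 methyl equatorial the axial face of the C3 carbonyl is shielded by the syn-axial C1 methyl, so hydride enters equatorially and gives the axial alkoxide trans to the C5 methyl (new C3 centre S, as known for 3,3,5-trimethylcyclohexanone), which is silylated in the same flask.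

Step 8
Reactants: 12 triethyl{[(1S,5S)-3,3,5-trimethyl-4-methylidenecyclohexyl]oxy}silane; 13 (2E)-3-methyl-4-oxobut-2-en-1-yl acetate
Product: 14 (2E)-4-hydroxy-3-methyl-5-[(4S)-2,6,6-trimethyl-4-(triethylsilyloxy)cyclohex-1-en-1-yl]pent-2-en-1-yl acetate
Conditions: Me2AlCl (2.5 equiv), CH2Cl2, −78 to −20 °C
Reagents that add atoms: none
Why: Lewis-acid-promoted intermolecular carbonyl-ene reaction, in which the 1,1-disubstituted C6=C7 alkene adds through C7 to the activated aldehyde while the only allylic hydrogen, the axial C5–H, is transferred to oxygen; this forms the C7–C8 bond, moves the double bond to the tetrasubstituted C5=C6 position and erases the C5 centre after it has done its work, the new C8 carbinol centre being formed unselectively, which is harmless.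

Step 9
Reactants: 14 (2E)-4-hydroxy-3-methyl-5-[(4S)-2,6,6-trimethyl-4-(triethylsilyloxy)cyclohex-1-en-1-yl]pent-2-en-1-yl acetate
Product: 16 (2E)-4-[tert-butyl(dimethyl)silyl]oxy-5-[(4S)-4-hydroxy-2,6,6-trimethylcyclohex-1-en-1-yl]-3-methylpent-2-en-1-yl acetate, via bis-silyl ether 15 (not isolated)
Conditions: t-BuMe2SiOTf, 2,6-lutidine, CH2Cl2, −78 °C; then pyridinium p-toluenesulfonate, MeOH, rt
Reagents that add atoms: tert-butyldimethylsilyl trifluoromethanesulfonate, CC(C)(C)[Si](C)(C)OS(=O)(=O)C(F)(F)F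
Why: Silyl triflate silylation of the hindered allylic C8 alcohol followed by selective acid-catalysed methanolysis of the much more labile triethylsilyl ether (differential silyl ether lability) frees only the ring C3 hydroxyl.

Step 10
Reactants: 16 (2E)-4-[tert-butyl(dimethyl)silyl]oxy-5-[(4S)-4-hydroxy-2,6,6-trimethylcyclohex-1-en-1-yl]-3-methylpent-2-en-1-yl acetate
Product: 17 (2E)-4-[tert-butyl(dimethyl)silyl]oxy-5-[(1S,4R,6R)-4-hydroxy-2,2,6-trimethyl-7-oxabicyclo[4.1.0]heptan-1-yl]-3-methylpent-2-en-1-yl acetate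
Conditions: VO(acac)2 (5 mol %), t-BuOOH, CH2Cl2, rt
Reagents that add atoms: tert-butyl hydroperoxide, CC(C)(C)OO
Why: Vanadium-catalysed hydroxyl-directed epoxidation of a homoallylic alcohol; the peroxide bound to the C3 alkoxide–vanadium centre delivers oxygen to C5=C6 on the face of the hydroxyl, setting C5 (R) and C6 (S) cis to the C3 oxygen, while the C9=C10 alkene, which has no free hydroxyl nearby, should stay untouched.

Step 11
Reactants: 17 (2E)-4-[tert-butyl(dimethyl)silyl]oxy-5-[(1S,4R,6R)-4-hydroxy-2,2,6-trimethyl-7-oxabicyclo[4.1.0]heptan-1-yl]-3-methylpent-2-en-1-yl acetate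
Product: 18 (1S,4S,6R)-1-[(3E)-5-acetoxy-2-[tert-butyl(dimethyl)silyl]oxy-3-methylpent-3-en-1-yl]-2,2,6-trimethyl-7-oxabicyclo[4.1.0]heptan-4-yl 4-nitrobenzoate
Conditions: PPh3, diisopropyl azodicarboxylate, 4-nitrobenzoic acid, THF, 0 °C to rt
Reagents that add atoms: 4-nitrobenzoic acid, OC(=O)c1ccc(cc1)[N+](=O)[O-]
Why: Mitsunobu reaction; SN2 displacement of the C3 oxyphosphonium group by 4-nitrobenzoate inverts C3 to S, so that the C3 oxygen is now trans to the epoxide as in the target, and the ester protects C3 during the next two steps.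

Step 12
Reactants: 18 (1S,4S,6R)-1-[(3E)-5-acetoxy-2-[tert-butyl(dimethyl)silyl]oxy-3-methylpent-3-en-1-yl]-2,2,6-trimethyl-7-oxabicyclo[4.1.0]heptan-4-yl 4-nitrobenzoate
Product: 19 [(2E)-4-[tert-butyl(dimethyl)silyl]oxy-3-methyl-5-{(1S,4S,6R)-2,2,6-trimethyl-4-[(4-nitrobenzoyl)oxy]-7-oxabicyclo[4.1.0]heptan-1-yl}pent-2-en-1-yl]triphenylphosphonium bromide
Conditions: PPh3, NaBr, Pd(PPh3)4 (3 mol %), THF/MeOH, rt
Reagents that add atoms: triphenylphosphine, c1ccc(cc1)P(c1ccccc1)c1ccccc1; sodium bromide, [Na+].[Br-]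
Why: Palladium-catalysed allylic substitution (Tsuji–Trost type) with triphenylphosphine as nucleophile; zerovalent palladium ionises the primary allylic acetate and the phosphine attacks the unhindered C11 terminus of the π-allyl complex with the E alkene retained, under neutral conditions that spare the epoxide.

Step 13
Reactants: 19 [(2E)-4-[tert-butyl(dimethyl)silyl]oxy-3-methyl-5-{(1S,4S,6R)-2,2,6-trimethyl-4-[(4-nitrobenzoyl)oxy]-7-oxabicyclo[4.1.0]heptan-1-yl}pent-2-en-1-yl]triphenylphosphonium bromide; 20 (2E,4E,6E)-2,7-dimethylocta-2,4,6-trienedial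
Product: 23 (2E,4E,6E,8E,10E)-12-[tert-butyl(dimethyl)silyl]oxy-13-[(1S,4S,6R)-4-hydroxy-2,2,6-trimethyl-7-oxabicyclo[4.1.0]heptan-1-yl]-2,7,11-trimethyltrideca-2,4,6,8,10-pentaenal, via phosphonium ylide 21 (not isolated), via 4-nitrobenzoate polyenal 22 (not isolated)
Conditions: 20 (3 equiv), NaOMe, MeOH/CH2Cl2, 0 °C to rt; then I2 (cat.), CH2Cl2, rt, daylight
Reagents that add atoms: none
Why: Wittig olefination of the semistabilised allylic ylide with one aldehyde group of the symmetrical dialdehyde (used in excess to favour mono-olefination) forms the C11=C12 bond, methoxide then cleaves the activated 4-nitrobenzoate by transesterification, and iodine-catalysed equilibration should convert any 11Z isomer into the all-E polyene.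

Step 14
Reactants: 23 (2E,4E,6E,8E,10E)-12-[tert-butyl(dimethyl)silyl]oxy-13-[(1S,4S,6R)-4-hydroxy-2,2,6-trimethyl-7-oxabicyclo[4.1.0]heptan-1-yl]-2,7,11-trimethyltrideca-2,4,6,8,10-pentaenal
Product: 24 (2E,4E,6E,8E,10E)-12-hydroxy-13-[(1S,4S,6R)-4-hydroxy-2,2,6-trimethyl-7-oxabicyclo[4.1.0]heptan-1-yl]-2,7,11-trimethyltrideca-2,4,6,8,10-pentaenal
Conditions: Bu4NF, AcOH, THF, 0 °C to rt
Reagents that add atoms: none
Why: Fluoride-mediated desilylation, buffered with acetic acid, should remove the silyl ether from C8 without harming the polyenal or the epoxide.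

Step 15
Reactants: 24 (2E,4E,6E,8E,10E)-12-hydroxy-13-[(1S,4S,6R)-4-hydroxy-2,2,6-trimethyl-7-oxabicyclo[4.1.0]heptan-1-yl]-2,7,11-trimethyltrideca-2,4,6,8,10-pentaenal
Product: 25 (2E,4E,6E,8E,10E)-13-[(1S,4S,6R)-4-hydroxy-2,2,6-trimethyl-7-oxabicyclo[4.1.0]heptan-1-yl]-2,7,11-trimethyl-12-oxotrideca-2,4,6,8,10-pentaenal
Conditions: MnO2 (excess), CH2Cl2, rt, dark
Reagents that add atoms: none
Why: Chemoselective MnO2 oxidation of the allylic, polyene-conjugated C8 alcohol leaves the saturated C3 alcohol untouched and generates the base- and acid-sensitive β,γ-epoxy ketone only in the final neutral step, both C8 epimers converging on the target.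

Compound list
1 | (2S)-4-methoxy-2-methyl-4-oxobutanoic acid | COC(=O)C[C@H](C)C(=O)O | starting material
2 | methyl (3S)-4-chloro-3-methyl-4-oxobutanoate | COC(=O)C[C@H](C)C(Cl)=O | intermediate
3 | trimethyl[(2-methylprop-1-en-1-yl)oxy]silane | CC(C)=CO[Si](C)(C)C | starting material
4 | methyl (3S)-3,5,5-trimethyl-4,6-dioxohexanoate | COC(=O)C[C@H](C)C(=O)C(C)(C)C=O | intermediate
5 | methyl (3S)-6-hydroxy-3,5,5-trimethyl-4-oxohexanoate | COC(=O)C[C@H](C)C(=O)C(C)(C)CO | intermediate
6 | methyl (3S)-6-hydroxy-3,5,5-trimethyl-4-methylidenehexanoate | COC(=O)C[C@H](C)C(=C)C(C)(C)CO | intermediate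
7 | methyl (3S)-6-iodo-3,5,5-trimethyl-4-methylidenehexanoate | COC(=O)C[C@H](C)C(=C)C(C)(C)CI | intermediate
8 | methyl (3S)-6-lithio-3,5,5-trimethyl-4-methylidenehexanoate | COC(=O)C[C@H](C)C(=C)C(C)(C)C[Li] | intermediate
9 | lithium (5S)-1-methoxy-3,3,5-trimethyl-4-methylidenecyclohexan-1-olate (hemiketal carbon undefined) | [Li+].COC1([O-])C[C@H](C)C(=C)C(C)(C)C1 | intermediate
10 | (5S)-3,3,5-trimethyl-4-methylidenecyclohexan-1-one | C=C1[C@@H](C)CC(=O)CC1(C)C | intermediate
11 | lithium (1S,5S)-3,3,5-trimethyl-4-methylidenecyclohexan-1-olate | [Li+].C=C1[C@@H](C)C[C@H]([O-])CC1(C)C | intermediate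
12 | triethyl{[(1S,5S)-3,3,5-trimethyl-4-methylidenecyclohexyl]oxy}silane (oxygen trans to the C5 methyl) | C=C1[C@@H](C)C[C@H](O[Si](CC)(CC)CC)CC1(C)C | intermediate
13 | (2E)-3-methyl-4-oxobut-2-en-1-yl acetate | CC(=O)OC/C=C(\C)C=O | starting material
14 | (2E)-4-hydroxy-3-methyl-5-[(4S)-2,6,6-trimethyl-4-(triethylsilyloxy)cyclohex-1-en-1-yl]pent-2-en-1-yl acetate | CC(=O)OC/C=C(\C)C(O)CC1=C(C)C[C@H](O[Si](CC)(CC)CC)CC1(C)C | intermediate
15 | (2E)-4-[tert-butyl(dimethyl)silyl]oxy-3-methyl-5-[(4S)-2,6,6-trimethyl-4-(triethylsilyloxy)cyclohex-1-en-1-yl]pent-2-en-1-yl acetate | CC(=O)OC/C=C(\C)C(O[Si](C)(C)C(C)(C)C)CC1=C(C)C[C@H](O[Si](CC)(CC)CC)CC1(C)C | intermediate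
16 | (2E)-4-[tert-butyl(dimethyl)silyl]oxy-5-[(4S)-4-hydroxy-2,6,6-trimethylcyclohex-1-en-1-yl]-3-methylpent-2-en-1-yl acetate | CC(=O)OC/C=C(\C)C(O[Si](C)(C)C(C)(C)C)CC1=C(C)C[C@H](O)CC1(C)C | intermediate
17 | (2E)-4-[tert-butyl(dimethyl)silyl]oxy-5-[(1S,4R,6R)-4-hydroxy-2,2,6-trimethyl-7-oxabicyclo[4.1.0]heptan-1-yl]-3-methylpent-2-en-1-yl acetate (hydroxyl cis to the epoxide oxygen) | CC(=O)OC/C=C(\C)C(O[Si](C)(C)C(C)(C)C)C[C@@]12O[C@]1(C)C[C@H](O)CC2(C)C | intermediate
18 | (1S,4S,6R)-1-[(3E)-5-acetoxy-2-[tert-butyl(dimethyl)silyl]oxy-3-methylpent-3-en-1-yl]-2,2,6-trimethyl-7-oxabicyclo[4.1.0]heptan-4-yl 4-nitrobenzoate (ester oxygen trans to the epoxide oxygen) | CC(=O)OC/C=C(\C)C(O[Si](C)(C)C(C)(C)C)C[C@@]12O[C@]1(C)C[C@@H](OC(=O)c3ccc(cc3)[N+](=O)[O-])CC2(C)C | intermediate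
19 | [(2E)-4-[tert-butyl(dimethyl)silyl]oxy-3-methyl-5-{(1S,4S,6R)-2,2,6-trimethyl-4-[(4-nitrobenzoyl)oxy]-7-oxabicyclo[4.1.0]heptan-1-yl}pent-2-en-1-yl]triphenylphosphonium bromide | [Br-].CC(C)(C)[Si](C)(C)OC(C[C@@]12O[C@]1(C)C[C@@H](OC(=O)c3ccc(cc3)[N+](=O)[O-])CC2(C)C)/C(C)=C/C[P+](c4ccccc4)(c5ccccc5)c6ccccc6 | intermediate
20 | (2E,4E,6E)-2,7-dimethylocta-2,4,6-trienedial | C\C(C=O)=C/C=C/C=C(C)/C=O | starting material
21 | phosphonium ylide of 19 (C11=P) | CC(C)(C)[Si](C)(C)OC(C[C@@]12O[C@]1(C)C[C@@H](OC(=O)c3ccc(cc3)[N+](=O)[O-])CC2(C)C)/C(C)=C/C=P(c4ccccc4)(c5ccccc5)c6ccccc6 | intermediate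
22 | (1S,4S,6R)-1-[(3E,5E,7E,9E,11E)-2-[tert-butyl(dimethyl)silyl]oxy-3,7,12-trimethyl-13-oxotrideca-3,5,7,9,11-pentaen-1-yl]-2,2,6-trimethyl-7-oxabicyclo[4.1.0]heptan-4-yl 4-nitrobenzoate | C\C(C=O)=C/C=C/C=C(C)/C=C/C=C(\C)C(O[Si](C)(C)C(C)(C)C)C[C@@]12O[C@]1(C)C[C@@H](OC(=O)c3ccc(cc3)[N+](=O)[O-])CC2(C)C | intermediate
23 | (2E,4E,6E,8E,10E)-12-[tert-butyl(dimethyl)silyl]oxy-13-[(1S,4S,6R)-4-hydroxy-2,2,6-trimethyl-7-oxabicyclo[4.1.0]heptan-1-yl]-2,7,11-trimethyltrideca-2,4,6,8,10-pentaenal | C\C(C=O)=C/C=C/C=C(C)/C=C/C=C(\C)C(O[Si](C)(C)C(C)(C)C)C[C@@]12O[C@]1(C)C[C@@H](O)CC2(C)C | intermediate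
24 | (2E,4E,6E,8E,10E)-12-hydroxy-13-[(1S,4S,6R)-4-hydroxy-2,2,6-trimethyl-7-oxabicyclo[4.1.0]heptan-1-yl]-2,7,11-trimethyltrideca-2,4,6,8,10-pentaenal | C\C(C=O)=C/C=C/C=C(C)/C=C/C=C(\C)C(O)C[C@@]12O[C@]1(C)C[C@@H](O)CC2(C)C | intermediate
25 | (2E,4E,6E,8E,10E)-13-[(1S,4S,6R)-4-hydroxy-2,2,6-trimethyl-7-oxabicyclo[4.1.0]heptan-1-yl]-2,7,11-trimethyl-12-oxotrideca-2,4,6,8,10-pentaenal | C\C(C=O)=C/C=C/C=C(C)/C=C/C=C(\C)C(=O)C[C@@]12O[C@]1(C)C[C@@H](O)CC2(C)C | target

Total step count: 15. Longest linear sequence: 15 steps (1 to 25); 3, 13 and 20 enter as purchased building blocks.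

Steps most likely to fail

Step 8. The Me2AlCl-complexed enal may be attacked at its C=C bond (conjugate ene reaction or cycloaddition) instead of at the carbonyl carbon, or the developing tertiary cation at C6 may suffer a methyl shift from C1 before proton loss. The fallback sets out from 12 and uses formaldehyde as a far more reliable enophile: paraformaldehyde and Me2AlCl should give 2-[(4S)-2,6,6-trimethyl-4-(triethylsilyloxy)cyclohex-1-en-1-yl]ethan-1-ol F4, which buffered Dess–Martin periodinane oxidises to [(4S)-2,6,6-trimethyl-4-(triethylsilyloxy)cyclohex-1-en-1-yl]acetaldehyde F5. A Nozaki–Hiyama–Kishi coupling (CrCl2, catalytic NiCl2, DMF) with (2E)-3-iodobut-2-en-1-yl acetate F6, made by acetylation of (2E)-3-iodobut-2-en-1-ol, then forms the C8–C9 bond and comes back to the route at 14.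

Step 6. Direct attack of t-BuLi on the ester, quenching of the alkyllithium by proton transfer from the ester α-position, or anionic vinyl migration may compete with ring closure. The fallback closes the same C2–C3 bond by metathesis and sets out from 2: 3-methylbut-2-en-1-ylzinc bromide adds with allylic transposition to give methyl (3S)-3,5,5-trimethyl-4-oxohept-6-enoate F1. Cp2TiMe2 (toluene, 70 °C) methylenates both the ketone and the ester carbonyl to give (4S)-2-methoxy-4,6,6-trimethyl-5-methylideneocta-1,7-diene F2. Ring-closing metathesis with the second-generation Grubbs catalyst between the vinyl group and the enol ether gives (5S)-1-methoxy-3,3,5-trimethyl-4-methylidenecyclohex-1-ene F3, and dilute HCl in THF hydrolyses the enol ether, coming back to the route at 10.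

Step 11. Displacement at the ring carbon C3 may be slow, so that elimination of the activated hydroxyl or recovery of unreacted alcohol takes over. The fallback sets out from 17 and separates activation from displacement: Tf2O and pyridine (−20 °C) give (1S,4R,6R)-1-[(3E)-5-acetoxy-2-[tert-butyl(dimethyl)silyl]oxy-3-methylpent-3-en-1-yl]-2,2,6-trimethyl-7-oxabicyclo[4.1.0]heptan-4-yl trifluoromethanesulfonate F7, which caesium 4-nitrobenzoate with 18-crown-6 in toluene displaces with inversion, coming back to the route at 18.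

Further compounds
F1 | step 6 | methyl (3S)-3,5,5-trimethyl-4-oxohept-6-enoate | COC(=O)C[C@H](C)C(=O)C(C)(C)C=C
F2 | step 6 | (4S)-2-methoxy-4,6,6-trimethyl-5-methylideneocta-1,7-diene | COC(=C)C[C@H](C)C(=C)C(C)(C)C=C
F3 | step 6 | (5S)-1-methoxy-3,3,5-trimethyl-4-methylidenecyclohex-1-ene | COC1=CC(C)(C)C(=C)[C@@H](C)C1
F4 | step 8 | 2-[(4S)-2,6,6-trimethyl-4-(triethylsilyloxy)cyclohex-1-en-1-yl]ethan-1-ol | OCCC1=C(C)C[C@H](O[Si](CC)(CC)CC)CC1(C)C
F5 | step 8 | [(4S)-2,6,6-trimethyl-4-(triethylsilyloxy)cyclohex-1-en-1-yl]acetaldehyde | O=CCC1=C(C)C[C@H](O[Si](CC)(CC)CC)CC1(C)C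
F6 | step 8 | (2E)-3-iodobut-2-en-1-yl acetate | CC(=O)OC/C=C(\C)I
F7 | step 11 | (1S,4R,6R)-1-[(3E)-5-acetoxy-2-[tert-butyl(dimethyl)silyl]oxy-3-methylpent-3-en-1-yl]-2,2,6-trimethyl-7-oxabicyclo[4.1.0]heptan-4-yl trifluoromethanesulfonate | CC(=O)OC/C=C(\C)C(O[Si](C)(C)C(C)(C)C)C[C@@]12O[C@]1(C)C[C@H](OS(=O)(=O)C(F)(F)F)CC2(C)C
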